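**Retrosynthetic overview**
1. Ludongnin A ⇒ C16 methylenation and C15 ketone (ozonolysis of a C15 exo-methylene) ⇒ ring D by C8–C15 closure (Pd(OAc)2) ⇒ ring C by C9–C11 closure (SmI2) ⇒ a spiro bis-lactone (6,19-γ-lactone on ring A, 7,20-δ-lactone with C8H2–C9H2) plus a C11–C16 iodide whose C13 centre comes from an Evans alkylation.
2. Bis-lactone ⇒ "tether release" (acylal hydrolysis, NaBH4, double lactonisation) ⇒ Baeyer–Villiger oxidation ⇒ a cyclobutanone.
3. Key disconnection: C19–C4 and C6–C5 are made together by intramolecular [2+2] cycloaddition of an alkoxyketene (C19=C6=O), hung on the C20 oxygen, to the C4=C5 alkene of ring A. The C19–O–C20 ether and the C19–C6 bond are temporary.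
4. Enabling feature: in the target C19 (on C4), C6 (on C5) and C20 (on C10) all stand on one face of ring A, C20–O is homoallylic to C4=C5, and the lactone oxygen sits between C19 and C6, where a Baeyer–Villiger insertion next to an alkoxy-bearing C19 places it.
5. Ring order: ring A (C10 by Pd-catalysed asymmetric allylation) → temporary oxane + cyclobutanone → γ-lactone → δ-lactone → ring C → ring D.

Key step: step 7

Remark: ent-kaurane numbering (C1–C20) is used for all intermediates; centres that are erased later (C4 in 4, C8 in 28–33, C16 in 37–38) are left undefined in the SMILES.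
Remark: the (S,S) antipode of the Trost ligand is written for step 1; which antipode delivers (R)-3 is to be confirmed by the sign of rotation on the first run, and the (R,R) ligand is used if it proves opposite.

**Step 1**
Reactants: 1 ethyl 2-oxocyclohexane-1-carboxylate; 2 allyl acetate
Product: 3 ethyl (R)-1-allyl-2-oxocyclohexane-1-carboxylate
Conditions: [Pd(C3H5)Cl]2 (1 mol %), (S,S)-DACH-phenyl Trost ligand (2.5 mol %), tetramethylguanidine, toluene, 0 °C
Reagents that add atoms: none
Why: Palladium-catalysed asymmetric allylic alkylation (Tsuji–Trost) of the β-ketoester enolate, in which the chiral pocket of the ligand should differentiate the enolate faces and set the quaternary C10.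

**Step 2**
Reactants: 3 ethyl (R)-1-allyl-2-oxocyclohexane-1-carboxylate
Product: 4 ethyl (1R)-1-allyl-3-methyl-2-oxocyclohexane-1-carboxylate (mixture at the methyl-bearing carbon)
Conditions: LiN(i-Pr)2 (1.1 equiv), THF, −78 °C; MeI, −78 → 0 °C
Reagents that add atoms: iodomethane, CI
Why: Ketone enolate alkylation at the only enolisable α-carbon (the other is quaternary) places the future C18 methyl on C4; the new centre is not controlled and is erased in step 3.

**Step 3**
Reactants: 4 ethyl (1R)-1-allyl-3-methyl-2-oxocyclohexane-1-carboxylate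
Product: 5 ethyl (R)-1-allyl-3-methyl-2-(trifluoromethylsulfonyloxy)cyclohex-2-ene-1-carboxylate
Conditions: KN(SiMe3)2, THF, −78 °C; PhNTf2, −78 → 0 °C
Reagents that add atoms: N-phenylbis(trifluoromethanesulfonimide), O=S(=O)(N(c1ccccc1)S(=O)(=O)C(F)(F)F)C(F)(F)F
Why: Enol triflate formation from the potassium enolate is regiospecific because C4–H is the only α-hydrogen, which fixes the double bond at C4=C5.

**Step 4**
Reactants: 5 ethyl (R)-1-allyl-3-methyl-2-(trifluoromethylsulfonyloxy)cyclohex-2-ene-1-carboxylate
Product: 6 ethyl (R)-1-allyl-3-methylcyclohex-2-ene-1-carboxylate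
Conditions: Pd(OAc)2 (5 mol %), PPh3, HCO2H, n-Bu3N, DMF, 60 °C
Reagents that add atoms: none
Why: Palladium-catalysed formate reduction of the vinyl triflate (oxidative addition, decarboxylation to a palladium hydride, reductive elimination) should leave the trisubstituted C4=C5 alkene where the triflate stood.

**Step 5**
Reactants: 6 ethyl (R)-1-allyl-3-methylcyclohex-2-ene-1-carboxylate
Product: 7 [(R)-1-allyl-3-methylcyclohex-2-en-1-yl]methanol
Conditions: LiAlH4, Et2O, 0 °C
Reagents that add atoms: none
Why: Hydride reduction of the ester gives the C20 primary alcohol, homoallylic to C4=C5, without touching C10.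

**Step 6**
Reactants: 7 [(R)-1-allyl-3-methylcyclohex-2-en-1-yl]methanol; 8 bromoacetic acid
Product: 9 2-{[(R)-1-allyl-3-methylcyclohex-2-en-1-yl]methoxy}acetic acid
Conditions: NaH (2.5 equiv), THF, 0 °C → reflux; then aq. HCl
Reagents that add atoms: none
Why: Williamson ether synthesis with sodium bromoacetate hangs the two carbons that become C19 and C6 on the C20 oxygen.

**Step 7**
Reactants: 9 2-{[(R)-1-allyl-3-methylcyclohex-2-en-1-yl]methoxy}acetic acid
Product: 12 tricyclic cyclobutanone (ring A + temporary oxane C19–O–C20 + cyclobutanone C4–C19–C6(=O)–C5; allyl on C10), via acid chloride 10 (not isolated), via alkoxyketene 11 (not isolated)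
Conditions: (COCl)2, DMF (cat.), CH2Cl2, 0 °C → rt, evaporate; then slow addition to Et3N (5 equiv), toluene, reflux, final 0.005 M
Reagents that add atoms: none
Why: Et3N dehydrochlorinates acid chloride 10 to alkoxyketene 11, whose electrophilic carbonyl carbon C6 bonds to the less substituted alkene carbon C5 while the alkoxy-bearing carbon C19 bonds to the more substituted C4 in a concerted, asynchronous [2+2] cycloaddition. The closest known reaction type is the intramolecular alkoxyketene–alkene [2+2] cycloaddition that turns (homoallyloxy)ketenes with a more substituted distal alkene carbon into 2-oxabicyclo[3.1.1]heptan-6-ones. Two rings close: the six-membered oxane C19–O–C20–C10–C5–C4 in the bridged (crossed) mode by the C19–C4 bond, and the cyclobutanone C4–C19–C6–C5 by the C6–C5 bond across it. C4 and C5 are set cis because the ketene adds suprafacially to the alkene, and both on the C20 face because the three-atom tether O–C20–C10 from the only existing stereocentre C10 cannot reach the other face; C19 is fixed by the cage. The step needs regioselectivity (C6 to C5, not to C4), secured by polarisation of the trisubstituted alkene toward a tertiary C4 cation, and chemoselectivity over the allyl group, secured by its longer four-atom tether and lower nucleophilicity; high dilution suppresses ketene dimerisation.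

**Step 8**
Reactants: 12 tricyclic cyclobutanone
Product: 13 lactone acetal (6,19-olide whose C19 also carries the C20 oxygen; allyl on C10)
Conditions: mCPBA (1.1 equiv), NaHCO3, CH2Cl2, 0 °C
Reagents that add atoms: 3-chloroperoxybenzoic acid, O=C(OO)c1cccc(Cl)c1
Why: Baeyer–Villiger oxidation, fast for the strained cyclobutanone, in which the α-alkoxy carbon C19 should migrate with retention in preference to C5 and so place the oxygen between C19 and C6; the monosubstituted allyl alkene is epoxidised far more slowly.

**Step 9**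
Reactants: 13 lactone acetal
Product: 14 lactone acetal with a 3-hydroxypropyl group on C10 (C7 alcohol)
Conditions: 9-BBN (0.5 M in THF), 0 °C → rt; then aq. NaOAc, 30% H2O2, 0 °C
Reagents that add atoms: hydrogen peroxide, OO
Why: Anti-Markovnikov hydroboration–oxidation of the terminal alkene with 9-BBN, which does not reduce the lactone, under a buffered oxidation that should leave the acylal intact.

**Step 10**
Reactants: 14 lactone acetal C7 alcohol
Product: 15 lactone acetal C7 carboxylic acid
Conditions: TEMPO (20 mol %), PhI(OAc)2 (2.5 equiv), MeCN/pH 7 phosphate buffer, rt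
Reagents that add atoms: water, O
Why: Nitroxyl-catalysed oxidation of the primary alcohol through the aldehyde hydrate to the acid under near-neutral conditions.

**Step 11**
Reactants: 15 lactone acetal C7 carboxylic acid
Product: 18 (4R,5R,10R) spiro bis-lactone (6,19-olide and 7,20-olide with C8H2–C9H2), via hydroxy aldehyde diacid 16 (not isolated), via dihydroxy diacid 17 (not isolated)
Conditions: LiOH, THF/H2O, 0 °C; NaBH4, 0 °C → rt; 2 M HCl to pH 1; then TsOH·H2O (cat.), toluene, 80 °C
Reagents that add atoms: none
Why: Hydroxide opens the acylal (ester hydrolysis) and frees the C19 aldehyde and C20–OH, NaBH4 reduces the aldehyde, and acid-catalysed lactonisation under thermodynamic control should give the only isomer in which both acids are lactonised (C19–O–C6 five-membered, C20–O–C7 six-membered).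

**Step 12**
Reactants: 19 methyl 4,4-dimethoxybutanoate
Product: 20 4,4-dimethoxybutanoic acid
Conditions: LiOH, THF/H2O, 0 °C → rt; 1 M HCl to pH 4 at 0 °C
Reagents that add atoms: lithium hydroxide, [Li+].[OH-]
Why: Ester saponification with a cold, mildly acidic work-up that keeps the dimethyl acetal.

**Step 13**
Reactants: 20 4,4-dimethoxybutanoic acid; 21 (R)-4-benzyl-1,3-oxazolidin-2-one
Product: 23 (R)-4-benzyl-3-(4,4-dimethoxybutanoyl)-1,3-oxazolidin-2-one, via mixed pivalic anhydride 22 (not isolated)
Conditions: t-BuCOCl, Et3N, THF, −20 °C; then LiCl, 21, −20 °C → rt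
Reagents that add atoms: none
Why: N-Acylation of the oxazolidinone through the mixed anhydride, which reacts at the less hindered acyl group.

**Step 14**
Reactants: 23 (R)-4-benzyl-3-(4,4-dimethoxybutanoyl)-1,3-oxazolidin-2-one; 24 allyl bromide
Product: 25 (R)-4-benzyl-3-[(R)-2-(2,2-dimethoxyethyl)pent-4-enoyl]-1,3-oxazolidin-2-one
Conditions: NaN(SiMe3)2, THF, −78 °C; allyl bromide, −78 → −40 °C
Reagents that add atoms: none
Why: Evans asymmetric alkylation, in which the chelated Z-enolate is allylated on the face away from the benzyl group of the (R)-auxiliary and should give the (R) centre that becomes C13.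

**Step 15**
Reactants: 25 (R)-4-benzyl-3-[(R)-2-(2,2-dimethoxyethyl)pent-4-enoyl]-1,3-oxazolidin-2-one
Product: 26 (R)-2-(2,2-dimethoxyethyl)pent-4-en-1-ol
Conditions: LiBH4, Et2O, H2O (1 equiv), 0 °C
Reagents that add atoms: none
Why: Reductive cleavage of the imide at the exocyclic carbonyl gives the primary alcohol (future C14) and returns the auxiliary without touching C13.

**Step 16**
Reactants: 26 (R)-2-(2,2-dimethoxyethyl)pent-4-en-1-ol
Product: 27 (R)-3-(iodomethyl)-1,1-dimethoxyhex-5-ene
Conditions: I2, PPh3, imidazole, CH2Cl2, 0 °C → rt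
Reagents that add atoms: iodine, II
Why: Appel-type iodination of the primary alcohol, buffered by imidazole so that the acetal survives.

**Step 17**
Reactants: 18 spiro bis-lactone; 27 (R)-3-(iodomethyl)-1,1-dimethoxyhex-5-ene
Product: 28 C8-alkylated bis-lactone (C8 carries CH2–C13H(allyl)–CH2–CH(OMe)2; C8 epimers)
Conditions: LiN(SiMe3)2 (1.05 equiv), THF, −78 °C; 27, DMPU, −78 → −20 °C
Reagents that add atoms: none
Why: Lactone enolate alkylation (SN2) at C8, the only α-CH2; C5–H of the γ-lactone lies between two quaternary carbons and should not be removed, and the C8 centre is erased in step 18.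

**Step 18**
Reactants: 28 C8-alkylated bis-lactone
Product: 30 C8=C9 unsaturated δ-lactone, via C8 phenylselenide 29 (not isolated)
Conditions: LiN(i-Pr)2, THF, −78 °C; PhSeBr; then 30% H2O2, pyridine, CH2Cl2, 0 °C → rt
Reagents that add atoms: none
Why: α-Selenenylation of the lactone enolate and selenoxide syn-elimination, expected to go toward the ring C9–H to give the endocyclic, conjugated alkene.

**Step 19**
Reactants: 30 C8=C9 unsaturated δ-lactone
Product: 31 unsaturated lactone C11 aldehyde
Conditions: 1 M HCl, THF, rt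
Reagents that add atoms: water, O
Why: Acid-catalysed hydrolysis of the dimethyl acetal, to which the lactones and alkenes are inert.

**Step 20**
Reactants: 31 unsaturated lactone C11 aldehyde
Product: 32 tricyclic alcohol (ring C closed by C9–C11; 11-OH; allyl on C13; C8–H)
Conditions: SmI2 (0.1 M in THF, 2.5 equiv), t-BuOH, THF, −78 °C
Reagents that add atoms: none
Why: Ketyl–olefin reductive cyclisation, in which the samarium ketyl of the aldehyde adds 6-endo to C9 (β-carbon of the unsaturated lactone) from the lactone face away from C5, the substituted arm of spiro C10, through a chair with the C13 allyl group equatorial; this should set C9 and C11 as in the target before t-BuOH protonates the enolate.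

**Step 21**
Reactants: 32 tricyclic alcohol
Product: 33 C11 tert-butyldimethylsilyl ether
Conditions: t-BuMe2SiOTf, 2,6-lutidine, CH2Cl2, −78 → 0 °C
Reagents that add atoms: tert-butyldimethylsilyl trifluoromethanesulfonate, CC(C)(C)[Si](C)(C)OS(=O)(=O)C(F)(F)F
Why: Silylation of the hindered secondary alcohol under non-basic conditions, which avoids translactonisation by a C11 alkoxide.

**Step 22**
Reactants: 33 C11 tert-butyldimethylsilyl ether
Product: 35 15-methylene bicyclo[3.2.1]octane (rings C and D closed; C16 is CH2), via silyl ketene acetal 34 (not isolated)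
Conditions: KN(SiMe3)2, t-BuMe2SiCl, THF, −78 °C; crude 34, Pd(OAc)2 (1 equiv), AcOH (0.5 equiv), DMSO, 45 °C
Reagents that add atoms: none
Why: Palladium-mediated oxidative cyclisation of a silyl ketene acetal onto an alkene (Saegusa–Ito-type cycloalkenylation), in which the C8 palladium enolate inserts the allyl alkene 5-exo and β-hydride elimination leaves the C15 exo-methylene; the C8–C15 bond can only form cis to the C13 side chain, which fixes the quaternary C8, and a ketene acetal at C5 would have no β-hydrogen and would only hydrolyse back.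

**Step 23**
Reactants: 35 15-methylene bicyclo[3.2.1]octane
Product: 36 C15 ketone
Conditions: O3, CH2Cl2/MeOH, −78 °C; then Me2S, → rt
Reagents that add atoms: ozone, [O-][O+]=O
Why: Ozonolysis of the only alkene in the molecule gives the cyclopentanone carbonyl at C15.

**Step 24**
Reactants: 36 C15 ketone
Product: 39 11-O-(tert-butyldimethylsilyl)ludongnin A, via Mannich base 37 (not isolated), via trimethylammonium iodide 38 (not isolated)
Conditions: LiN(SiMe3)2, THF, −78 °C; Me2N=CH2 I (Eschenmoser's salt), −78 °C → rt; MeI, CH2Cl2, rt; aq. NaHCO3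
Reagents that add atoms: N,N-dimethylmethyleneiminium iodide, C=[N+](C)C.[I-]
Why: Mannich reaction of the ketone enolate (C16 is the only enolisable position next to C15, and the ketone is more acidic than the lactones), then quaternisation and Hofmann-type elimination to the exocyclic enone.

**Step 25**
Reactants: 39 11-O-(tert-butyldimethylsilyl)ludongnin A
Product: 40 ludongnin A
Conditions: HF·pyridine, THF, 0 °C → rt
Reagents that add atoms: none
Why: Acidic fluoride desilylation frees the C11 hydroxyl without conjugate addition to the exo-methylene ketone.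

**Compound list**
1 | ethyl 2-oxocyclohexane-1-carboxylate | CCOC(=O)C1CCCCC1=O | starting material
2 | allyl acetate | CC(=O)OCC=C | starting material
3 | ethyl (R)-1-allyl-2-oxocyclohexane-1-carboxylate | C=CC[C@]1(C(=O)OCC)CCCCC1=O | intermediate
4 | ethyl (1R)-1-allyl-3-methyl-2-oxocyclohexane-1-carboxylate (mixture at C3) | C=CC[C@]1(C(=O)OCC)CCCC(C)C1=O | intermediate
5 | ethyl (R)-1-allyl-3-methyl-2-(trifluoromethylsulfonyloxy)cyclohex-2-ene-1-carboxylate | C=CC[C@]1(C(=O)OCC)CCCC(C)=C1OS(=O)(=O)C(F)(F)F | intermediate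
6 | ethyl (R)-1-allyl-3-methylcyclohex-2-ene-1-carboxylate | C=CC[C@]1(C(=O)OCC)CCCC(C)=C1 | intermediate
7 | [(R)-1-allyl-3-methylcyclohex-2-en-1-yl]methanol | C=CC[C@]1(CO)CCCC(C)=C1 | intermediate
8 | bromoacetic acid | OC(=O)CBr | starting material
9 | 2-{[(R)-1-allyl-3-methylcyclohex-2-en-1-yl]methoxy}acetic acid | C=CC[C@]1(COCC(=O)O)CCCC(C)=C1 | intermediate
10 | 2-{[(R)-1-allyl-3-methylcyclohex-2-en-1-yl]methoxy}acetyl chloride | C=CC[C@]1(COCC(=O)Cl)CCCC(C)=C1 | intermediate
11 | {[(R)-1-allyl-3-methylcyclohex-2-en-1-yl]methoxy}ketene | C=CC[C@]1(COC=C=O)CCCC(C)=C1 | intermediate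
12 | tricyclic cyclobutanone (oxane C19–O–C20, ketone C6 between C19 and C5, allyl on C10; C4, C5, C10 as in the target) | C=CC[C@@]12CCC[C@@]3(C)[C@@H](OC1)C(=O)[C@@H]23 | intermediate
13 | lactone acetal (6,19-olide, C19–O–C20 acetal bridge, allyl on C10) | C=CC[C@@]12CCC[C@@]3(C)[C@@H](OC1)OC(=O)[C@@H]23 | intermediate
14 | lactone acetal C7 alcohol (3-hydroxypropyl on C10) | OCCC[C@@]12CCC[C@@]3(C)[C@@H](OC1)OC(=O)[C@@H]23 | intermediate
15 | lactone acetal C7 carboxylic acid | OC(=O)CC[C@@]12CCC[C@@]3(C)[C@@H](OC1)OC(=O)[C@@H]23 | intermediate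
16 | hydroxy aldehyde diacid (C19 CHO, C20 OH, C6 and C7 CO2H) | OC(=O)CC[C@]1(CO)CCC[C@@](C)(C=O)[C@H]1C(=O)O | intermediate
17 | dihydroxy diacid (C19 OH, C20 OH, C6 and C7 CO2H) | OC(=O)CC[C@]1(CO)CCC[C@@](C)(CO)[C@H]1C(=O)O | intermediate
18 | (4R,5R,10R) spiro bis-lactone (6,19-olide and 7,20-olide) | O=C1CC[C@@]2(CCC[C@@]3(C)COC(=O)[C@H]32)CO1 | intermediate
19 | methyl 4,4-dimethoxybutanoate | COC(=O)CCC(OC)OC | starting material
20 | 4,4-dimethoxybutanoic acid | OC(=O)CCC(OC)OC | intermediate
21 | (R)-4-benzyl-1,3-oxazolidin-2-one | O=C1N[C@H](Cc2ccccc2)CO1 | starting material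
22 | 4,4-dimethoxybutanoic pivalic anhydride | COC(OC)CCC(=O)OC(=O)C(C)(C)C | intermediate
23 | (R)-4-benzyl-3-(4,4-dimethoxybutanoyl)-1,3-oxazolidin-2-one | COC(OC)CCC(=O)N1[C@H](Cc2ccccc2)COC1=O | intermediate
24 | allyl bromide | C=CCBr | starting material
25 | (R)-4-benzyl-3-[(R)-2-(2,2-dimethoxyethyl)pent-4-enoyl]-1,3-oxazolidin-2-one | C=CC[C@H](CC(OC)OC)C(=O)N1[C@H](Cc2ccccc2)COC1=O | intermediate
26 | (R)-2-(2,2-dimethoxyethyl)pent-4-en-1-ol | C=CC[C@H](CC(OC)OC)CO | intermediate
27 | (R)-3-(iodomethyl)-1,1-dimethoxyhex-5-ene | C=CC[C@H](CC(OC)OC)CI | intermediate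
28 | C8-alkylated bis-lactone (C8 epimers; C13 S side chain) | O=C1C(C[C@H](CC=C)CC(OC)OC)C[C@@]2(CCC[C@@]3(C)COC(=O)[C@H]32)CO1 | intermediate
29 | C8 phenylselenide of 28 | O=C1C(C[C@H](CC=C)CC(OC)OC)([Se]c4ccccc4)C[C@@]2(CCC[C@@]3(C)COC(=O)[C@H]32)CO1 | intermediate
30 | C8=C9 unsaturated δ-lactone, dimethyl acetal | O=C1C(C[C@H](CC=C)CC(OC)OC)=C[C@@]2(CCC[C@@]3(C)COC(=O)[C@H]32)CO1 | intermediate
31 | C8=C9 unsaturated δ-lactone, C11 aldehyde | O=C1C(C[C@H](CC=C)CC=O)=C[C@@]2(CCC[C@@]3(C)COC(=O)[C@H]32)CO1 | intermediate
32 | tricyclic alcohol (ring C closed; 11-OH; 13-allyl; C9, C11, C13 as in the target; C8–H undefined) | C=CC[C@@H]1C[C@@H](O)[C@H]2[C@@]3(CCC[C@@]4(C)COC(=O)[C@H]43)COC(=O)C2C1 | intermediate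
33 | C11 tert-butyldimethylsilyl ether of 32 | C=CC[C@@H]1C[C@@H](O[Si](C)(C)C(C)(C)C)[C@H]2[C@@]3(CCC[C@@]4(C)COC(=O)[C@H]43)COC(=O)C2C1 | intermediate
34 | silyl ketene acetal of the δ-lactone (C7=C8) | C=CC[C@@H]1C[C@@H](O[Si](C)(C)C(C)(C)C)[C@H]2[C@@]3(CCC[C@@]4(C)COC(=O)[C@H]43)COC(O[Si](C)(C)C(C)(C)C)=C2C1 | intermediate
35 | 15-methylene bicyclo[3.2.1]octane bis-lactone, 11-O-silyl (all centres as in the target) | C1C(=C)[C@]23C[C@H]1C[C@@H](O[Si](C)(C)C(C)(C)C)[C@H]2[C@@]1(CCC[C@@]2(C)COC(=O)[C@H]21)COC3=O | intermediate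
36 | C15 ketone (16,17-dinor-ludongnin A skeleton plus C16H2), 11-O-silyl | C1C(=O)[C@]23C[C@H]1C[C@@H](O[Si](C)(C)C(C)(C)C)[C@H]2[C@@]1(CCC[C@@]2(C)COC(=O)[C@H]21)COC3=O | intermediate
37 | 16-(dimethylaminomethyl) ketone (C16 undefined) | CN(C)CC1C(=O)[C@]23C[C@H]1C[C@@H](O[Si](C)(C)C(C)(C)C)[C@H]2[C@@]1(CCC[C@@]2(C)COC(=O)[C@H]21)COC3=O | intermediate
38 | trimethylammonium iodide of 37 | C[N+](C)(C)CC1C(=O)[C@]23C[C@H]1C[C@@H](O[Si](C)(C)C(C)(C)C)[C@H]2[C@@]1(CCC[C@@]2(C)COC(=O)[C@H]21)COC3=O.[I-] | intermediate
39 | 11-O-(tert-butyldimethylsilyl)ludongnin A | C=C1C(=O)[C@]23C[C@H]1C[C@@H](O[Si](C)(C)C(C)(C)C)[C@H]2[C@@]1(CCC[C@@]2(C)COC(=O)[C@H]21)COC3=O | intermediate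
40 | ludongnin A | C=C1C(=O)[C@]23C[C@H]1C[C@@H](O)[C@H]2[C@@]1(CCC[C@@]2(C)COC(=O)[C@H]21)COC3=O | target

**Totals**
Total step count: 25. Longest linear sequence: 20 steps (steps 1–11 and 17–25); steps 12–16 make the iodide 27.

**Steps most likely to fail**

Step 7. The ketene may dimerise or oligomerise before it cyclises, may add in the fused sense (C19 to C5), or may add to the allyl group. Fallback: set out from acid 9 and convert it, through acid chloride 10 and pyrrolidine, into the pyrrolidine amide F1. Tf2O and 2,4,6-collidine in 1,2-dichloroethane at reflux give the keteniminium triflate F2, which is far more electrophilic than the ketene and cannot dimerise. Its intramolecular [2+2] cycloaddition gives the cyclobutaniminium triflate F3, and hydrolysis with aqueous NaHCO3 brings the route back at cyclobutanone 12.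

Step 20. The aldehyde may be reduced or pinacol-coupled without C–C bond formation, or the ketyl may add to the wrong face of C9. Fallback: set out from aldehyde 31 and close ring C by an intramolecular Stetter reaction (triazolium carbene catalyst, catalytic KN(SiMe3)2, toluene), a polar acyl-anion addition to C9, to give the C11 ketone F4. C9 is then α to a ketone and can be equilibrated with base toward the isomer with the spiro carbon and the allyl group both equatorial on ring C. NaBH4 in MeOH at −40 °C, delivering hydride to the face away from C10, brings the route back at alcohol 32.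

Step 22. The silyl ketene acetal may be protodesilylated or dehydrogenated instead of cyclising, and enolisation may partly occur at the γ-lactone. Fallback: set out from silyl ketene acetal 34 and treat it with N-bromosuccinimide to give the C8 bromo lactone F5. Ozonolysis of the allyl group (O3, then PPh3) gives the bromo aldehyde F6. SmI2 in THF at −78 °C generates the C8 samarium enolate regiospecifically and closes ring D by a Reformatsky-type aldol reaction to the C15 hydroxy lactone F7. Dess–Martin periodinane brings the route back at ketone 36, and step 23 is then not needed.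

**Further compounds**
F1 | step 7 | 1-(2-{[(R)-1-allyl-3-methylcyclohex-2-en-1-yl]methoxy}acetyl)pyrrolidine | C=CC[C@]1(COCC(=O)N2CCCC2)CCCC(C)=C1
F2 | step 7 | keteniminium triflate from F1 | C=CC[C@]1(COC=C=[N+]2CCCC2)CCCC(C)=C1.[O-]S(=O)(=O)C(F)(F)F
F3 | step 7 | cyclobutaniminium triflate (pyrrolidinium analogue of 12) | C=CC[C@@]12CCC[C@@]3(C)[C@@H](OC1)C(=[N+]1CCCC1)[C@@H]23.[O-]S(=O)(=O)C(F)(F)F
F4 | step 20 | tricyclic C11 ketone (11-oxo analogue of 32) | C=CC[C@@H]1CC(=O)[C@H]2[C@@]3(CCC[C@@]4(C)COC(=O)[C@H]43)COC(=O)C2C1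
F5 | step 22 | C8 bromo lactone of 33 | C=CC[C@@H]1C[C@@H](O[Si](C)(C)C(C)(C)C)[C@H]2[C@@]3(CCC[C@@]4(C)COC(=O)[C@H]43)COC(=O)C2(Br)C1
F6 | step 22 | C8 bromo lactone C15 aldehyde | O=CC[C@@H]1C[C@@H](O[Si](C)(C)C(C)(C)C)[C@H]2[C@@]3(CCC[C@@]4(C)COC(=O)[C@H]43)COC(=O)C2(Br)C1
F7 | step 22 | C15 hydroxy bicyclo[3.2.1]octane bis-lactone, 11-O-silyl | C1C(O)[C@]23C[C@H]1C[C@@H](O[Si](C)(C)C(C)(C)C)[C@H]2[C@@]1(CCC[C@@]2(C)COC(=O)[C@H]21)COC3=O
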